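**Plan**

1. The retrosynthesis cuts the two bonds that join the benzylic carbons of ring B to the diol carbons, C4–C3 and C1–C2. Ring B is a cyclohexene ring fused to aromatic ring A, so C4 and C1 are the termini of an o-quinodimethane. C2–C3 (one oxygen and one carboxyl-level carbon on each, the two C–O bonds trans) is an E-enediol alkene, a dehydro form of tartaric acid.
2. The diene precursor is an o-benzylbenzaldehyde joined by a Suzuki–Miyaura sp2–sp3 coupling. The dienophile is the C2-symmetric bis(pivaldehyde acetal) of dehydrotartaric acid, made from D-(−)-tartaric acid.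
3. Forward ring order: photoenolization of the aldehyde dearomatizes ring A, and one Diels–Alder event closes ring B and sets C1, C2 and C3 together with a temporary C4 hydroxyl.
4. The C4 oxygen then captures the C2 carboxyl as a γ-lactone, which tells the two carboxyl carbons apart. The free C3 carboxyl is reduced to CH2OH, and one hydrogenolysis removes the benzyl ethers and the C4 oxygen.
5. Stereochemistry: the absolute configuration comes from D-tartaric acid. It is stored in the two (S) acetal carbons while C2/C3 are planar (self-regeneration of stereocentres) and returned by addition anti to both tert-butyl groups. The relative configuration comes from the E,E-dienol, the E alkene and the endo orientation.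

Key step: step 8

Remark: tetralin locants follow the target name (C1 aryl methine, C2 carboxyl carbinol, C3 hydroxymethyl carbinol, C4 methylene); the E isomer of the ene-dilactone dienophile is assumed to be the thermodynamically preferred alkene isomer.

Step 1
Reactants: 1 D-(−)-tartaric acid
Product: 2 (2S,2'S,5S,5'S)-2,2'-di-tert-butyl-[5,5'-bi(1,3-dioxolane)]-4,4'-dione
Conditions: t-BuCHO (2.5 equiv), TsOH·H2O (cat.), H2SO4 (cat.), pentane, reflux, Dean–Stark; recrystallization
Reagents that add atoms: pivaldehyde (2,2-dimethylpropanal), CC(C)(C)C=O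
Why: Acid-catalysed acetalization of both α-hydroxy acid units with azeotropic removal of water (pivaldehyde acetal template of the self-regeneration-of-stereocentres type) should close two 1,3-dioxolan-4-ones, the thermodynamically preferred cis arrangement (tert-butyl cis to the ring-junction substituent) setting both new acetal carbons as S under control of the tartrate carbons.

Step 2
Reactants: 2 (2S,2'S,5S,5'S)-2,2'-di-tert-butyl-[5,5'-bi(1,3-dioxolane)]-4,4'-dione
Product: 5 (E)-(2S,2'S)-2,2'-di-tert-butyl-[5,5'-bi(1,3-dioxolanylidene)]-4,4'-dione, via monobromide 3 (not isolated), via Z-alkene 4 (not isolated)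
Conditions: NBS (1.05 equiv), AIBN (cat.), PhCF3, 80 °C; then Et3N, CH2Cl2, 0 °C to rt; then iodine (5 mol %), visible light, rt
Reagents that add atoms: none
Why: Wohl–Ziegler bromination should abstract a captodative ring-junction C–H and deliver bromine trans to tert-butyl, triethylamine then removes the acidic neighbouring C–H with loss of bromide (anti elimination, hence the Z alkene first), and iodine-atom addition–elimination equilibrates this to the E alkene in which the two lactone dipoles oppose each other; the acetal stereocentres are untouched and now hold the only stereochemical information.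

Step 3
Reactants: 6 3,4-dihydroxy-5-methoxybenzaldehyde
Product: 7 3,4-bis(benzyloxy)-5-methoxybenzaldehyde
Conditions: BnBr (2.4 equiv), K2CO3, DMF, 60 °C
Reagents that add atoms: benzyl bromide, BrCc1ccccc1
Why: Williamson ether synthesis, in which both phenoxides are alkylated by benzyl bromide to protect the catechol as hydrogenolysable ethers.

Step 4
Reactants: 7 3,4-bis(benzyloxy)-5-methoxybenzaldehyde
Product: 8 [3,4-bis(benzyloxy)-5-methoxyphenyl]methanol
Conditions: NaBH4, MeOH/THF, 0 °C
Reagents that add atoms: none
Why: Borohydride reduction of the aryl aldehyde to the benzylic alcohol, to which benzyl ethers are inert.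

Step 5
Reactants: 8 [3,4-bis(benzyloxy)-5-methoxyphenyl]methanol
Product: 9 1,2-bis(benzyloxy)-5-(bromomethyl)-3-methoxybenzene
Conditions: PBr3 (0.4 equiv), CH2Cl2, 0 °C
Reagents that add atoms: phosphorus tribromide, BrP(Br)Br
Why: PBr3 should convert the benzylic alcohol into the bromide by substitution of the intermediate phosphite ester, the two meta-alkoxy groups tempering ionization so that the bromide can be handled without solvolysis.

Step 6
Reactants: 10 4-(benzyloxy)-2-bromo-5-methoxybenzaldehyde
Product: 11 4-(benzyloxy)-5-methoxy-2-(4,4,5,5-tetramethyl-1,3,2-dioxaborolan-2-yl)benzaldehyde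
Conditions: B2pin2, PdCl2(dppf) (3 mol %), KOAc, 1,4-dioxane, 90 °C
Reagents that add atoms: bis(pinacolato)diboron, CC1(C)OB(OC1(C)C)B1OC(C)(C)C(C)(C)O1
Why: Miyaura borylation (oxidative addition of the aryl bromide, acetate-assisted transmetalation with B2pin2, reductive elimination), which tolerates the ortho formyl group under the weak base KOAc.

Step 7
Reactants: 11 4-(benzyloxy)-5-methoxy-2-(4,4,5,5-tetramethyl-1,3,2-dioxaborolan-2-yl)benzaldehyde; 9 1,2-bis(benzyloxy)-5-(bromomethyl)-3-methoxybenzene
Product: 12 4-(benzyloxy)-2-[[3,4-bis(benzyloxy)-5-methoxyphenyl]methyl]-5-methoxybenzaldehyde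
Conditions: Pd(PPh3)4 (5 mol %), K3PO4 (3 equiv), toluene/H2O, 80 °C
Reagents that add atoms: none
Why: Suzuki–Miyaura sp2–sp3 coupling of the arylboronate with the benzylic bromide should build the diarylmethane and place the doubly benzylic CH2 ortho to the aldehyde, which is the hydrogen donor needed for photoenolization.

Step 8
Reactants: 12 4-(benzyloxy)-2-[[3,4-bis(benzyloxy)-5-methoxyphenyl]methyl]-5-methoxybenzaldehyde; 5 (E)-(2S,2'S)-2,2'-di-tert-butyl-[5,5'-bi(1,3-dioxolanylidene)]-4,4'-dione
Product: 14 dispiro Diels–Alder adduct (1S,2S,3S,4R; both acetal carbons S), via E,E-dienol 13 (not isolated)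
Conditions: 5 (1.5 equiv), hν (365 nm LED), degassed toluene (0.05 M), 15 °C
Reagents that add atoms: none
Why: Proposed new method: excitation of the aryl aldehyde of 12 should trigger 1,5-hydrogen transfer from the doubly benzylic ortho CH2 to the carbonyl oxygen (photoenolization), dearomatizing ring A to the (E,E)-hydroxy-o-quinodimethane 13, which is trapped in a concerted, asynchronous, suprafacial [4π+2π] Diels–Alder reaction by the tetrasubstituted, doubly captodative alkene 5, closing six-membered ring B by intermolecular cycloaddition (two spiro junctions) with rearomatization of ring A as the driving force. The closest known reaction type is the photoenolization/Diels–Alder reaction (and the thermal cycloaddition of α-hydroxy-α'-aryl-o-quinodimethanes) with fumarates and with 5-alkylidene-1,3-dioxolan-4-ones; what is new is a tetrasubstituted enediol-derived dienophile that sets two vicinal fully substituted carbinol carbons at once. C1 and C4 follow from the E,E geometry of 13 (aryl and hydroxyl both outward, since the Z dienol reverts to 12 by 1,5-H shift and an inward aryl is sterically disfavoured), and C2/C3 follow from the E alkene, so the two C–O bonds end up trans, as do the two carbonyl carbons. Facial selectivity comes from the C2-symmetric reagent: both tert-butyl groups shield the same face, so the diene adds to the face of the two acetal hydrogens, which fixes the absolute configuration. Because 5 is C2-symmetric there is no regiochemical issue; the one selectivity that must be earned is orientation (carbonyl endo at the hydroxyl-bearing terminus, ring oxygen endo at the aryl-bearing terminus), expected from the endo preference and O–H···O contact at the small hydroxyl terminus and from the smaller ring-oxygen side meeting the bulky aryl group, as in fumarate additions to α-hydroxy-α'-aryl-o-quinodimethanes. The step needs light that only 12 absorbs, an excess of the flat, tied-back dienophile to outrun dienol reversion, and exclusion of oxygen.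

Step 9
Reactants: 14 dispiro Diels–Alder adduct
Product: 16 lactone acid (1S,2S,3S,4S), via lactone acylal 15 (not isolated)
Conditions: TFA (20 mol %), CH2Cl2, 0 °C to rt; then LiOH·H2O (3 equiv), THF/H2O, 0 °C; then 1 M HCl to pH 2, 0 °C to rt
Reagents that add atoms: lithium hydroxide, [Li+].[OH-]
Why: Acid should ionize the para-alkoxybenzylic C4–OH to a quinone-methide-like cation that only the C2 acylal carbonyl can reach through a five-membered transition state (the C3 carbonyl would give a β-lactone), so a γ-lactone forms with inversion at C4 and loss of pivaldehyde, after which hydroxide opens the remaining activated acylal by acyl substitution (any opened lactone re-closes on acidification) to leave the C3 carboxyl free and thereby differentiated from the C2 carboxyl; C1, C2 and C3 are not involved.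

Step 10
Reactants: 16 lactone acid
Product: 17 lactone triol (1S,2S,3S,4S)
Conditions: BH3·SMe2 (5 equiv), THF, 0 °C to rt; then MeOH
Reagents that add atoms: none
Why: Chemoselective borane reduction, in which BH3 reduces the free carboxylic acid through an acyloxyborane far faster than the lactone, should give the C3 hydroxymethyl group without touching any stereocentre.

Step 11
Reactants: 17 lactone triol
Product: 18 plicatic acid
Conditions: H2 (1–3 atm), Pd/C (10% palladium on carbon), THF/H2O, AcOH (cat.), rt
Reagents that add atoms: none
Why: Catalytic hydrogenolysis should cleave the three aryl benzyl ethers and the benzylic C4–O bond of the lactone (benzyl-ester-type alkyl–oxygen cleavage, made easy by the para-oxygen), which frees the C2 carboxylic acid and leaves C4 as the methylene of the target; C1, C2 and C3 are unaffected.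

**Compound list**

1 | D-(−)-tartaric acid, (2S,3S)-2,3-dihydroxybutanedioic acid | OC(=O)[C@@H](O)[C@H](O)C(=O)O | starting material
2 | (2S,2'S,5S,5'S)-2,2'-di-tert-butyl-[5,5'-bi(1,3-dioxolane)]-4,4'-dione (carbonyl at C4, ring junction at C5, each tert-butyl cis to the other ring) | CC(C)(C)[C@H]1O[C@H](C(=O)O1)[C@@H]1O[C@H](C(C)(C)C)OC1=O | intermediate
3 | monobromide of 2 (bromine at one ring-junction carbon, trans to tert-butyl) | CC(C)(C)[C@H]1O[C@](Br)(C(=O)O1)[C@@H]1O[C@H](C(C)(C)C)OC1=O | intermediate (not isolated)
4 | (Z)-(2S,2'S)-2,2'-di-tert-butyl-[5,5'-bi(1,3-dioxolanylidene)]-4,4'-dione | CC(C)(C)[C@H]1O/C(=C2\O[C@H](C(C)(C)C)OC2=O)C(=O)O1 | intermediate (not isolated)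
5 | (E)-(2S,2'S)-2,2'-di-tert-butyl-[5,5'-bi(1,3-dioxolanylidene)]-4,4'-dione (ring oxygens trans, carbonyls trans, both tert-butyl groups on one face) | CC(C)(C)[C@H]1O/C(=C2/O[C@H](C(C)(C)C)OC2=O)C(=O)O1 | intermediate
6 | 3,4-dihydroxy-5-methoxybenzaldehyde | COc1cc(C=O)cc(O)c1O | starting material
7 | 3,4-bis(benzyloxy)-5-methoxybenzaldehyde | COc1cc(C=O)cc(OCc2ccccc2)c1OCc1ccccc1 | intermediate
8 | [3,4-bis(benzyloxy)-5-methoxyphenyl]methanol | COc1cc(CO)cc(OCc2ccccc2)c1OCc1ccccc1 | intermediate
9 | 1,2-bis(benzyloxy)-5-(bromomethyl)-3-methoxybenzene | COc1cc(CBr)cc(OCc2ccccc2)c1OCc1ccccc1 | intermediate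
10 | 4-(benzyloxy)-2-bromo-5-methoxybenzaldehyde | COc1cc(C=O)c(Br)cc1OCc1ccccc1 | starting material
11 | 4-(benzyloxy)-5-methoxy-2-(4,4,5,5-tetramethyl-1,3,2-dioxaborolan-2-yl)benzaldehyde | COc1cc(C=O)c(B2OC(C)(C)C(C)(C)O2)cc1OCc1ccccc1 | intermediate
12 | 4-(benzyloxy)-2-[[3,4-bis(benzyloxy)-5-methoxyphenyl]methyl]-5-methoxybenzaldehyde | COc1cc(C=O)c(Cc2cc(OC)c(OCc3ccccc3)c(OCc3ccccc3)c2)cc1OCc1ccccc1 | intermediate
13 | (E,E)-hydroxy-o-quinodimethane (photoenol of 12; hydroxyl and aryl both outward on the two exocyclic alkenes) | O/C=C1\C=C(OC)C(OCc2ccccc2)=C/C1=C\c1cc(OC)c(OCc2ccccc2)c(OCc2ccccc2)c1 | intermediate (not isolated)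
14 | (1S,2S,3S,4R)-7-(benzyloxy)-1-[3,4-bis(benzyloxy)-5-methoxyphenyl]-4-hydroxy-6-methoxy-1,2,3,4-tetrahydronaphthalene with C2 and C3 each spiro-fused to C5 of a (2S)-2-tert-butyl-1,3-dioxolan-4-one (C1 aryl cis to the C2 ring oxygen and trans to the C2 carbonyl; C2–O and C3–O trans; C4–OH cis to the C3 carbonyl) | COc1cc2c(cc1OCc1ccccc1)[C@H](c1cc(OC)c(OCc3ccccc3)c(OCc3ccccc3)c1)[C@]3(O[C@H](C(C)(C)C)OC3=O)[C@@]4(O[C@H](C(C)(C)C)OC4=O)[C@@H]2O | intermediate
15 | lactone acylal (1S,2S,3S,4S): γ-lactone between the C2 carbonyl and the C4 oxygen, free C2–OH, C3 still spiro-fused to the (2S)-2-tert-butyl-1,3-dioxolan-4-one | COc1cc2c(cc1OCc1ccccc1)[C@H](c1cc(OC)c(OCc3ccccc3)c(OCc3ccccc3)c1)[C@@]3(O)C(=O)O[C@@H]2[C@]34O[C@H](C(C)(C)C)OC4=O | intermediate (not isolated)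
16 | lactone acid (1S,2S,3S,4S): γ-lactone between the C2 carbonyl and the C4 oxygen, C2–OH and C3–OH trans, free C3 carboxylic acid, three benzyl ethers | COc1cc2c(cc1OCc1ccccc1)[C@H](c1cc(OC)c(OCc3ccccc3)c(OCc3ccccc3)c1)[C@@]3(O)C(=O)O[C@@H]2[C@@]3(O)C(=O)O | intermediate
17 | lactone triol (1S,2S,3S,4S): as 16 with CH2OH in place of the C3 carboxyl | COc1cc2c(cc1OCc1ccccc1)[C@H](c1cc(OC)c(OCc3ccccc3)c(OCc3ccccc3)c1)[C@@]3(O)C(=O)O[C@@H]2[C@@]3(O)CO | intermediate
18 | plicatic acid, (1S,2S,3R)-1-(3,4-dihydroxy-5-methoxyphenyl)-2,3,7-trihydroxy-3-(hydroxymethyl)-6-methoxy-1,2,3,4-tetrahydronaphthalene-2-carboxylic acid | COc1cc2c(cc1O)[C@H](c1cc(O)c(O)c(OC)c1)[C@@](O)(C(=O)O)[C@](O)(CO)C2 | target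

**Step count and risks**

Total steps: 11. Longest linear sequence: 8 steps (6 → 7 → 8 → 9 → 12 → 14 → 16 → 17 → 18; steps 3, 4, 5, 7, 8, 9, 10, 11).

Step 8 (proposed new method). What may go wrong: reketonization of the photoenol back to 12 faster than cycloaddition to the hindered alkene; triplet energy transfer from excited 12 to 5, which would isomerize 5 and erode facial control; or poor endo orientation. The fallback uses known chemistry, sets out from 12 and returns at 14. Compound 12 is irradiated in SO2-saturated benzene so that the dienol is trapped by cheletropic addition as the crystalline cis-hydroxysulfone, cis-5-(benzyloxy)-3-[3,4-bis(benzyloxy)-5-methoxyphenyl]-6-methoxy-1,3-dihydro-2-benzothiophen-1-ol 2,2-dioxide F1 (racemic; its stereocentres are lost again on extrusion). F1 is then heated with 5 in toluene at 80–110 °C in the dark. Thermal disrotatory extrusion of SO2 releases only the E,E-dienol at a low stationary concentration, and the same Diels–Alder addition should give 14 with no excited state in the flask. This hydroxysulfone sequence is the established thermal entry to α-hydroxy-α'-aryl-o-quinodimethanes and their fumarate-type cycloadducts. It removes the photochemical failure modes but does not by itself correct a poor endo orientation.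

Step 2. What may go wrong: opening of an acylal ring by β-alkoxide elimination from the enolate formed in the base step, or incomplete Z to E equilibration. The fallback sets out from 2 and returns at 5. Both captodative C–H bonds of 2 are brominated (NBS 2.2 equiv, AIBN) to the 5,5'-dibromide F2. F2 is reduced with zinc dust in THF (1,2-debromination, no base and no enolate). The E isomer 5 is collected by crystallization after the same iodine-catalysed equilibration.

Step 10. What may go wrong: competing borane reduction of the α-hydroxy lactone, or stalling of the hindered tertiary carboxyl as a stable borate. The fallback sets out from 16 and returns at 17. The acid is activated with isobutyl chloroformate and N-methylmorpholine in THF at −15 °C as the mixed carbonic anhydride F3. F3 is reduced in the same flask with aqueous NaBH4, which should attack the anhydride carbonyl far faster than the lactone.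

Further compounds
F1 | step 8 | cis-5-(benzyloxy)-3-[3,4-bis(benzyloxy)-5-methoxyphenyl]-6-methoxy-1,3-dihydro-2-benzothiophen-1-ol 2,2-dioxide (racemic, one enantiomer drawn) | O[C@H]1c2cc(OC)c(OCc3ccccc3)cc2[C@@H](c2cc(OC)c(OCc3ccccc3)c(OCc3ccccc3)c2)S1(=O)=O
F2 | step 2 | 5,5'-dibromide of 2 (each bromine trans to the tert-butyl group of its ring) | CC(C)(C)[C@H]1O[C@](Br)(C(=O)O1)[C@]1(Br)O[C@H](C(C)(C)C)OC1=O
F3 | step 10 | mixed isobutyl carbonic anhydride of lactone acid 16 | COc1cc2c(cc1OCc1ccccc1)[C@H](c1cc(OC)c(OCc3ccccc3)c(OCc3ccccc3)c1)[C@@]3(O)C(=O)O[C@@H]2[C@@]3(O)C(=O)OC(=O)OCC(C)C
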